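**Strategy.** The route rests on cutting the cyclohexane bond between the quaternary carbon (CH3, CH2OAr) and the adjacent CH that carries the acetoxypropyl chain, beside the ring carbon bearing the isopropylidene. With the CH2O carbon as a carboxyl, these atoms and the C=CMe2 unit form a γ,δ-unsaturated acid, the product of an Ireland–Claisen shift. The precursor is an eight-membered lactone whose ring oxygen sits on the CMe2 carbon beside an exocyclic E alkylidene. One operation contracts it to the cyclohexane, sets both new stereocentres from the existing methyl-bearing centre, creates the tetrasubstituted alkene and frees the carboxyl. The lactone comes from metathesis of an ester of two small fragments.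

Key step: step 8

Remark: compounds 9 to 13 are carried as mixtures at the carbon alpha to the carboxyl group, because step 8 makes this carbon a planar ketene acetal carbon; racemic 5, silyl ether 1 and bromocoumarin 18 are taken as commercial.

Step 1
Reactants: 1 tert-butyldimethyl(pent-4-yn-1-yloxy)silane; 2 acetone
Product: 3 7-[(tert-butyldimethylsilyl)oxy]-2-methylhept-3-yn-2-ol
Conditions: n-BuLi, THF, −78 °C; then 2, −78 to 0 °C; H2O
Reagents that add atoms: none
Why: 1,2-Addition of the lithium acetylide to the ketone should give the tertiary propargylic alcohol; no stereocentre is formed.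

Step 2
Reactants: 3 7-[(tert-butyldimethylsilyl)oxy]-2-methylhept-3-yn-2-ol
Product: 4 (3E)-7-[(tert-butyldimethylsilyl)oxy]-3-ethenyl-2-methylhept-3-en-2-ol
Conditions: CH2=CHMgCl (4 equiv), THF, 65 °C; aq. NH4Cl
Reagents that add atoms: vinylmagnesium chloride, C=C[Mg]Cl
Why: Alkoxide-directed anti-carbomagnesiation of the propargylic alcohol places vinyl on the alkyne carbon next to the carbinol and magnesium on the far carbon inside a five-membered chelate, so protonation should leave the silyloxypropyl chain cis to the vinyl group (E alkene).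

Step 3
Reactants: 5 (3E)-pent-3-en-2-ol (racemic)
Product: 6 (2R,3E)-pent-3-en-2-yl propanoate
Conditions: lipase B from Candida antarctica (immobilised), vinyl propanoate, hexane, 25 °C, to about half conversion
Reagents that add atoms: vinyl propanoate, CCC(=O)OC=C
Why: Kinetic resolution by lipase (serine hydrolase) transesterification should acylate the R alcohol much faster (alkenyl as large group, methyl as medium group), which sets the carbinol centre; the S alcohol stays unreacted and is separated.

Step 4
Reactants: 6 (2R,3E)-pent-3-en-2-yl propanoate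
Product: 9 (2RS,3S,4E)-2,3-dimethylhex-4-enoic acid, via silyl ketene acetal 7 (not isolated), via trimethylsilyl ester 8 (not isolated)
Conditions: LiN(iPr)2, THF, −78 °C; Me3SiCl; −78 to 25 °C; 1 M HCl
Reagents that add atoms: none
Why: Ireland–Claisen rearrangement through a chair with the carbinol methyl equatorial should transfer the C–O chirality to the new C-3 stereocentre (S) and give the E alkene; C-2 is left unassigned because it is enolised in step 8.

Step 5
Reactants: 9 (2RS,3S,4E)-2,3-dimethylhex-4-enoic acid; 4 (3E)-7-[(tert-butyldimethylsilyl)oxy]-3-ethenyl-2-methylhept-3-en-2-ol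
Product: 11 (3E)-7-[(tert-butyldimethylsilyl)oxy]-3-ethenyl-2-methylhept-3-en-2-yl (2RS,3S,4E)-2,3-dimethylhex-4-enoate, via acyl chloride 10 (not isolated)
Conditions: 9, (COCl)2, DMF (cat.), CH2Cl2, 0 to 25 °C, evaporate; 4, n-BuLi, THF, −78 °C, then 10, −78 to 0 °C
Reagents that add atoms: none
Why: Nucleophilic acyl substitution of the acyl chloride by the lithium tertiary alkoxide should give the hindered ester without acid, which would ionise the tertiary allylic alcohol; no stereocentre is formed.

Step 6
Reactants: 11 (3E)-7-[(tert-butyldimethylsilyl)oxy]-3-ethenyl-2-methylhept-3-en-2-yl (2RS,3S,4E)-2,3-dimethylhex-4-enoate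
Product: 12 (3RS,4S,5Z,7E)-7-{4-[(tert-butyldimethylsilyl)oxy]butylidene}-3,4,8,8-tetramethyl-3,4,7,8-tetrahydro-2H-oxocin-2-one
Conditions: second-generation Grubbs catalyst RuCl2(=CHPh)(H2IMes)(PCy3) (10 mol%), toluene (0.001 M), 80 °C
Reagents that add atoms: none
Why: Ring-closing olefin metathesis between the vinyl and propenyl groups (loss of propene) should close the eight-membered lactone, helped by the gem-dimethyl group and three sp2 ring atoms; the ring can hold only the cis alkene and both C-3 epimers should close.

Step 7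
Reactants: 12 (3RS,4S,5Z,7E)-7-{4-[(tert-butyldimethylsilyl)oxy]butylidene}-3,4,8,8-tetramethyl-3,4,7,8-tetrahydro-2H-oxocin-2-one
Product: 13 (3RS,4S,7E)-7-{4-[(tert-butyldimethylsilyl)oxy]butylidene}-3,4,8,8-tetramethyloxocan-2-one
Conditions: TsNHNH2, NaOAc, DME–H2O, 85 °C
Reagents that add atoms: none
Why: Diimide reduction (concerted syn transfer of H2 from HN=NH) should take the strained cis-disubstituted ring alkene much faster than the trisubstituted exocyclic alkene; no stereocentre is formed.

Step 8
Reactants: 13 (3RS,4S,7E)-7-{4-[(tert-butyldimethylsilyl)oxy]butylidene}-3,4,8,8-tetramethyloxocan-2-one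
Product: 16 (1S,2S,6S)-2-{3-[(tert-butyldimethylsilyl)oxy]propyl}-1,6-dimethyl-3-(propan-2-ylidene)cyclohexane-1-carboxylic acid, via cyclic silyl ketene acetal 14 (not isolated), via trimethylsilyl ester 15 (not isolated)
Conditions: LiN(iPr)2, Me3SiCl, Et3N, THF, −78 °C; then toluene, 25 to 80 °C; H2O, pH 5
Reagents that add atoms: none
Why: Proposed new method: enolisation and silylation should give the endocyclic silyl ketene acetal 14, in which the O–CMe2–C(=CH–chain) unit is an allyl ester with an exocyclic terminus, and a chair [3,3] shift then joins the lactone α-carbon to the alkylidene carbon while the ring C–O bond breaks, so the eight-membered lactone contracts to the cyclohexane and the freed carbon becomes the isopropylidene. The closest known reaction type is the Ireland–Claisen ring contraction of unsaturated medium and large lactones, established for endocyclic allylic alkenes and here extended to an exocyclic alkylidene. The carbocycle closes by C1–C2 bond formation, a 6-endo attack of the ketene acetal carbon on the alkylidene carbon through a bicyclo[3.3.1]-like transition state in which the CH2CH2 tether links the ketene acetal terminus to the central allyl carbon, an arrangement the boat cannot reach. C1 is set by the ring-enforced cis ketene acetal geometry (carboxyl carbon axial, methyl equatorial), C2 by the E alkylidene geometry (chain trans to the carboxyl carbon, cis to the C1 methyl), and the face by the existing C6 methyl, which stays equatorial because its axial position would clash with the chain. The step needs rearrangement to outrun fragmentation of the ester enolate, which silylation in situ at −78 °C should secure.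

Step 9
Reactants: 16 (1S,2S,6S)-2-{3-[(tert-butyldimethylsilyl)oxy]propyl}-1,6-dimethyl-3-(propan-2-ylidene)cyclohexane-1-carboxylic acid
Product: 17 [(1S,2S,6S)-2-{3-[(tert-butyldimethylsilyl)oxy]propyl}-1,6-dimethyl-3-(propan-2-ylidene)cyclohexyl]methanol
Conditions: LiAlH4, THF, 0 to 65 °C; H2O, NaOH
Reagents that add atoms: none
Why: Hydride reduction of the hindered carboxylic acid should give the neopentyl alcohol; the silyl ether and the tetrasubstituted alkene are inert and no stereocentre is touched.

Step 10
Reactants: 17 [(1S,2S,6S)-2-{3-[(tert-butyldimethylsilyl)oxy]propyl}-1,6-dimethyl-3-(propan-2-ylidene)cyclohexyl]methanol; 18 7-bromo-2H-chromen-2-one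
Product: 19 7-{[(1S,2S,6S)-2-{3-[(tert-butyldimethylsilyl)oxy]propyl}-1,6-dimethyl-3-(propan-2-ylidene)cyclohexyl]methoxy}-2H-chromen-2-one
Conditions: Pd2(dba)3 (2 mol%), RockPhos (6 mol%), Cs2CO3, toluene, 90 °C
Reagents that add atoms: none
Why: Palladium-catalysed C–O cross-coupling (Buchwald–Hartwig etherification) forms the ether bond at the aryl carbon by oxidative addition of zerovalent palladium into C–Br and reductive elimination of the alkoxide, so no substitution at the neopentyl carbon is needed.

Step 11
Reactants: 19 7-{[(1S,2S,6S)-2-{3-[(tert-butyldimethylsilyl)oxy]propyl}-1,6-dimethyl-3-(propan-2-ylidene)cyclohexyl]methoxy}-2H-chromen-2-one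
Product: 21 3-[(1S,2S,3S)-2,3-dimethyl-2-{[(2-oxo-2H-chromen-7-yl)oxy]methyl}-6-(propan-2-ylidene)cyclohexyl]propyl acetate (CNP0318693.1), via primary alcohol 20 (not isolated)
Conditions: Bu4NF, THF, 0 °C; then Ac2O, DMAP (cat.), 0 to 25 °C
Reagents that add atoms: acetic anhydride, CC(=O)OC(C)=O
Why: Fluoride cleavage of the silyl ether followed by acylation of the primary alkoxide in the same flask should give the acetate; the aryl ether, lactone and stereocentres are untouched.

**Compound list**

1 | tert-butyldimethyl(pent-4-yn-1-yloxy)silane | C#CCCCO[Si](C)(C)C(C)(C)C | starting material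
2 | acetone | CC(C)=O | starting material
3 | 7-[(tert-butyldimethylsilyl)oxy]-2-methylhept-3-yn-2-ol | CC(C)(O)C#CCCCO[Si](C)(C)C(C)(C)C | intermediate
4 | (3E)-7-[(tert-butyldimethylsilyl)oxy]-3-ethenyl-2-methylhept-3-en-2-ol | CC(C)(O)/C(C=C)=C/CCCO[Si](C)(C)C(C)(C)C | intermediate
5 | (3E)-pent-3-en-2-ol, racemic | C/C=C/C(C)O | starting material
6 | (2R,3E)-pent-3-en-2-yl propanoate | C/C=C/[C@@H](C)OC(=O)CC | intermediate
7 | trimethyl({1-[(2R,3E)-pent-3-en-2-yloxy]prop-1-en-1-yl}oxy)silane (silyl ketene acetal) | C/C=C/[C@@H](C)OC(O[Si](C)(C)C)=CC | intermediate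
8 | trimethylsilyl (2RS,3S,4E)-2,3-dimethylhex-4-enoate | C/C=C/[C@H](C)C(C)C(=O)O[Si](C)(C)C | intermediate
9 | (2RS,3S,4E)-2,3-dimethylhex-4-enoic acid | C/C=C/[C@H](C)C(C)C(O)=O | intermediate
10 | (2RS,3S,4E)-2,3-dimethylhex-4-enoyl chloride | C/C=C/[C@H](C)C(C)C(Cl)=O | intermediate
11 | (3E)-7-[(tert-butyldimethylsilyl)oxy]-3-ethenyl-2-methylhept-3-en-2-yl (2RS,3S,4E)-2,3-dimethylhex-4-enoate | C/C=C/[C@H](C)C(C)C(=O)OC(C)(C)/C(C=C)=C/CCCO[Si](C)(C)C(C)(C)C | intermediate
12 | (3RS,4S,5Z,7E)-7-{4-[(tert-butyldimethylsilyl)oxy]butylidene}-3,4,8,8-tetramethyl-3,4,7,8-tetrahydro-2H-oxocin-2-one | O=C1OC(C)(C)/C(=C/CCCO[Si](C)(C)C(C)(C)C)/C=C\[C@H](C)C1C | intermediate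
13 | (3RS,4S,7E)-7-{4-[(tert-butyldimethylsilyl)oxy]butylidene}-3,4,8,8-tetramethyloxocan-2-one | O=C1OC(C)(C)/C(=C/CCCO[Si](C)(C)C(C)(C)C)CC[C@H](C)C1C | intermediate
14 | (4S,7E)-7-{4-[(tert-butyldimethylsilyl)oxy]butylidene}-3,4,8,8-tetramethyl-2-[(trimethylsilyl)oxy]-5,6,7,8-tetrahydro-4H-oxocine (cyclic silyl ketene acetal) | C[Si](C)(C)OC1=C(C)[C@@H](C)CC\C(=C/CCCO[Si](C)(C)C(C)(C)C)C(C)(C)O1 | intermediate
15 | trimethylsilyl (1S,2S,6S)-2-{3-[(tert-butyldimethylsilyl)oxy]propyl}-1,6-dimethyl-3-(propan-2-ylidene)cyclohexane-1-carboxylate | CC(C)(C)[Si](C)(C)OCCC[C@H]1C(=C(C)C)CC[C@H](C)[C@]1(C)C(=O)O[Si](C)(C)C | intermediate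
16 | (1S,2S,6S)-2-{3-[(tert-butyldimethylsilyl)oxy]propyl}-1,6-dimethyl-3-(propan-2-ylidene)cyclohexane-1-carboxylic acid | CC(C)(C)[Si](C)(C)OCCC[C@H]1C(=C(C)C)CC[C@H](C)[C@]1(C)C(O)=O | intermediate
17 | [(1S,2S,6S)-2-{3-[(tert-butyldimethylsilyl)oxy]propyl}-1,6-dimethyl-3-(propan-2-ylidene)cyclohexyl]methanol | CC(C)(C)[Si](C)(C)OCCC[C@H]1C(=C(C)C)CC[C@H](C)[C@]1(C)CO | intermediate
18 | 7-bromo-2H-chromen-2-one | O=c1ccc2ccc(Br)cc2o1 | starting material
19 | 7-{[(1S,2S,6S)-2-{3-[(tert-butyldimethylsilyl)oxy]propyl}-1,6-dimethyl-3-(propan-2-ylidene)cyclohexyl]methoxy}-2H-chromen-2-one | CC(C)(C)[Si](C)(C)OCCC[C@H]1C(=C(C)C)CC[C@H](C)[C@]1(C)COc1ccc2ccc(=O)oc2c1 | intermediate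
20 | 7-{[(1S,2S,6S)-2-(3-hydroxypropyl)-1,6-dimethyl-3-(propan-2-ylidene)cyclohexyl]methoxy}-2H-chromen-2-one | OCCC[C@H]1C(=C(C)C)CC[C@H](C)[C@]1(C)COc1ccc2ccc(=O)oc2c1 | intermediate
21 | 3-[(1S,2S,3S)-2,3-dimethyl-2-{[(2-oxo-2H-chromen-7-yl)oxy]methyl}-6-(propan-2-ylidene)cyclohexyl]propyl acetate | CC(=O)OCCC[C@H]1C(=C(C)C)CC[C@H](C)[C@]1(C)COc1ccc2ccc(=O)oc2c1 | target

**Total step count:** 11. **Longest linear sequence:** 9 steps (steps 3 to 11).

**Steps most likely to fail**

1. Step 8 (proposed new method). The lactone enolate may fragment by loss of the tertiary allylic alkoxide before it is silylated, or the ring may fail to fold into the chair so that ionisation of the ketene acetal takes over.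

2. Step 6. Intermolecular metathesis may outrun closure of the strained eight-membered ester ring, and turnover at the conjugated vinyl group may be slow.

3. Step 10. Reductive elimination at the crowded alkoxide may be slow, so that β-hydride elimination reduces the aryl bromide instead of coupling. The fallback forms the ether at the sp3 carbon and sets out from 17. Tf2O and 2,6-lutidine (CH2Cl2, −78 °C) should give [(1S,2S,6S)-2-{3-[(tert-butyldimethylsilyl)oxy]propyl}-1,6-dimethyl-3-(propan-2-ylidene)cyclohexyl]methyl trifluoromethanesulfonate F1. Displacement by the caesium salt of 7-hydroxy-2H-chromen-2-one (Cs2CO3, DMF, 50 °C, Williamson ether synthesis) comes back to the route at 19.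

**Further compounds**

F1 | step 10 | [(1S,2S,6S)-2-{3-[(tert-butyldimethylsilyl)oxy]propyl}-1,6-dimethyl-3-(propan-2-ylidene)cyclohexyl]methyl trifluoromethanesulfonate | CC(C)(C)[Si](C)(C)OCCC[C@H]1C(=C(C)C)CC[C@H](C)[C@]1(C)COS(=O)(=O)C(F)(F)F
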